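The numbers in the tables stem from a simulated flask from invented constants, noise included.

At early times the runs look alike: at 0.49 min the ochre run holds 0.007 M of product and the grey run, with twice the substrate, holds 0.008 M.

common to all: partner 0.600 M

|  | substrate | catalyst | time |
|---|---|---|---|
| ochre | 0.300 M | 0.00900 M |  |
| violet | 0.300 M | 0.0180 M |  |
| grey | 0.600 M | 0.00900 M |  |
| green | 0.900 M | 0.0180 M | 8.6 min |

| run | time / min | [product] / M |
|---|---|---|
| ochre run | 0.49 | 0.007 |
| ochre run | 1.5 | 0.026 |
| ochre run | 2.8 | 0.057 |
| ochre run | 4.5 | 0.121 |
| ochre run | 6.4 | 0.202 |
| ochre run | 8.6 | 0.258 |
| violet run | 0.49 | 0.006 |
| violet run | 1.5 | 0.038 |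
| violet run | 2.8 | 0.099 |
| violet run | 4.5 | 0.182 |
| violet run | 6.4 | 0.250 |
| violet run | 8.6 | 0.284 |
| grey run | 0.49 | 0.008 |
| grey run | 1.5 | 0.035 |
| grey run | 2.8 | 0.145 |
| grey run | 4.5 | 0.347 |
| grey run | 6.4 | 0.484 |
| grey run | 8.6 | 0.544 |

(scatter of a reading: 0.003 M)

* how the opening rate goes with [catalyst] round the charge of the ochre run: the exponent of the rate at two percent of substrate gone to product
* how the opening rate goes with [substrate] round the charge of the ochre run: the exponent of the rate at two percent of substrate gone to product (one fixed amount of product, the same in the runs compared)
* product in the green run at 8.6 min, as a share of the substrate charged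

- Overall: substrate + partner -> product, with catalyst as catalyst.
- Constant volume, constant temperature.
- Bound and free are read together.
- "The second partner" is partner.
- An order is taken over about fifteen percent of the charge, up and down.

I read the opening at 1.5 min, where the scatter is still 11.5 % of the ochre reading, so these are rough figures. Grey over ochre gives me a substrate exponent of 0.429, and violet over ochre gives a catalyst exponent of 0.547. Both are taken at one time, not at one amount of product.

The green run looks contradictory. It is charged with 0.900 M of substrate, more than any earlier run, and with the catalyst of the violet run. Yet I expect its share at 8.6 min to lie below the 86.0 % that the ochre run shows at that time.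

The puzzle clears when I reckon the ceiling share, 66.7 %: the smaller of the partner and substrate charges, divided by the substrate charge. The overall reaction takes one partner for each substrate, so in the green run partner is the limiting reagent, and the ceiling stands below the ochre share. In amount the green ceiling is 0.600 M of product, more than the ochre 0.258 M, but it is divided by a larger charge.

Whether the green run reaches its ceiling by 8.6 min I judge from the grey run, which has the same partner charge and holds 0.544 M at that time. The green run has more substrate and more catalyst than the grey run, and at 4.5 min the violet run, with more catalyst, and the grey run, with more substrate, each hold more product than the ochre run. So I estimate that the green run holds at least the grey amount, which is 60.4 % of the green charge. My reckoning puts the green share between that estimate and the ceiling, close under the ceiling.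

The forecast gives 0.75 for catalyst, above my exponent, 0.15 for substrate, below mine, and 66 % for the green share, noting that “Green has partner as the limiting reagent”.

The flask gives 0.74 for catalyst, 0.43 for substrate and 66.7 % for the green share.

    catalyst + substrate → catalyst-substrate complex (18.96 /M/min)
    catalyst-substrate complex + partner → product + catalyst (16.98 /M/min)
    2 partner ⇌ idle reagent dimer, settled at all times (29.40 /M)
    substrate + partner + product → 2 product (19.68 /M²/min)

Tying up partner as idle reagent dimer moves the readings by 65 scatter units, root mean square, yet it leaves the green share at 8.6 min where it stands. That share matches the ceiling of 66.7 %. For the grey run, with equal charges, the same rule gives a ceiling of 100 %, and its reading at 8.6 min is 90.7 % of the substrate charged.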